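## The problem

Target 23 is a 2,3-dihydro-1-benzofuran whose benzene ring (ring A) carries four contiguous, different substituents: O1 on C7a, the C3 methylene on C3a, a methoxy group on C4 and an (E)-4-hydroxycinnamoyl group on C7. Benzofuran locants are used below for the corresponding atoms of all intermediates. Placing the acyl group at C7 and not at C5 is the regiochemical core of the problem, because both positions of a preformed 4-methoxy-dihydrobenzofuran are activated by an oxygen. The only stereocentre is C2 (R), which carries the ring oxygen and the 2-hydroxypropan-2-yl group. Nothing else in the molecule can control it, so it has to be bought or made by an enantioselective reaction, and its C–O bond must then stay untouched. The cross-conjugated aryl enone is a Michael acceptor and is reducible, so organometallic reagents, hydride and hydrogenation are excluded once it is present. The phenol and the tertiary alcohol need masking. The C2–H/C3–H2 unit can be dehydrogenated to a benzofuran by a strong oxidant, which would destroy the stereocentre. The feature that opens the route is that ring A can be read as a cycloadduct: C7a(O1)=C3a–C4(OMe)=C5 is a 1,3-dioxygenated diene that can sit in a 4,5-dihydrofuran already holding C2, and C6–C7 with its acyl group is a terminal ynone, which is the enynone half of the chalcone.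

## Retrosynthesis

**23 from 22.** The two O–H groups of 23 are traced back to the bis-silyl ether 22 (two O–Si bonds cut). The phenol has to be masked against DDQ and the Grignard reagent. The tertiary alcohol has to be masked so that it cannot compete in the ring-forming hydroalkoxylation or consume the titanium reagent. Two tert-butyldimethylsilyl groups are chosen so that one fluoride treatment ends the synthesis. The tertiary ether is deliberately not a more labile silyl group, because it must survive an acetonide hydrolysis early on.

**22 from 14 and 20.** Ring A of 22 is cut at C5–C6 and C7–C7a, giving the chiral dihydrofuran diene 14 and the enynone 20, with the 1,4-cyclohexadiene 21 as the unisolated link. Compared with acylating or halogenating a finished arene, this cut fixes the position of every substituent through the polarity of the partners. It removes one ring and two skeletal bonds and leaves an achiral and a monocyclic fragment. The forward reaction has to give one regioisomer, react at the alkyne and not the enone of 20, and convert 21 to the arene by loss of two hydrogens and not by loss of O1.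

**20 from 15.** Enynone 20 is cut at the carbonyl–alkyne bond into the Weinreb amide 18 and ethynylmagnesium bromide 19. Amide 18 is cut at its C=C bond into aldehyde 16 and phosphonate 17, and 16 is the silyl ether of 4-hydroxybenzaldehyde 15. The amide route is preferred to an aldehyde addition and oxidation because it reaches the ketone oxidation level directly and sets the E-alkene in the olefination.

**14 from 10.** The exocyclic methylene C5 of 14 is removed to give the vinylogous carbonate 13 (C4=C5 cut), since carbonyl methylenation turns an ester OMe directly into the enol ether OMe that the target needs. Ester 13 comes from the trichloromethyl ketone 12, and 12 from the dihydrofuran 10 and trichloroacetyl chloride 11 (C3a–C4 cut). Acylation at the β-carbon of a cyclic enol ether is the natural way to put one carbon on C3a. The precursor 10 has lost the whole diene side arm.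

**10 from 6.** The enol ether 10 is opened at O1–C7a to the homopropargylic alcohol 9, which an endo-selective metal-vinylidene cycloisomerisation should close. Alkynol 9 comes from its C-silyl derivative 8, and 8 from the epoxide 6 and trimethylsilylacetylene 7 (C3–C3a cut). This places both remaining ring-A carbons with one reagent and leaves the C2–O bond untouched.

**6 from 1.** Epoxide 6 is traced to the diol 4 through the primary tosylate 5, the diol to the acetonide 3, and 3 through the tertiary alcohol 2 to methyl (R)-glycerate acetonide 1. The stereocentre of 1 becomes C2 of the target. No step breaks its C–O bond, and the CIP order of its substituents stays the same, so R in 1 means R in 23.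

## Roads not taken

**Alternative 1:** The dihydrofuran is cut at C2–C3 and O1–C2. The sulfone 6-bromo-3-methoxy-2-[(4-methylphenyl)sulfonylmethyl]phenol A2 would lose sulfinate with Cs2CO3 to give an ortho-quinone methide. An ammonium ylide made in the same flask from tert-butyl bromoacetate A3 and a cinchona-derived tertiary amine would add to the exocyclic CH2, and the phenoxide would displace the ammonium group to give tert-butyl (R)-7-bromo-4-methoxy-2,3-dihydro-1-benzofuran-2-carboxylate A1.
- Merits: ring A stays an aromatic throughout, C2 is made in the ring-forming step, and the C7 bromide is a ready handle for the acyl group.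
- Weak points: the quinone methide has no substituent on its CH2, so enantioselectivity rests entirely on how the chiral ammonium group biases the ylide. The new centre is α to an ester and α to an aryloxy group and can epimerise under the basic conditions. A2 is itself a 1,2,3,4-tetrasubstituted benzene that has to be made regioselectively. After A1 the route still needs methyl addition to the ester, protection, halogen–metal exchange and acylation by a cinnamoyl amide (1,2 against 1,4 addition), and deprotection.
- Comparison: the step count is similar and there is no labile diene, which is a real advantage. The chosen plan offers a configuration taken from the chiral pool, which needs no proof of enantiomeric purity, and a substitution pattern fixed by the cycloaddition.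

**Alternative 2:** The chalcone is cut at C7–C(=O) and C(=O)–Cα. (R)-2-(7-Iodo-4-methoxy-2,3-dihydro-1-benzofuran-2-yl)propan-2-ol A5, CO and 4-acetoxystyrene A6 would be joined with Pd(OAc)2, a bulky phosphine and Et3N in a carbonylative Heck reaction to give the acetate of the target A4.
- Merits: this is the most convergent end-game. The free tertiary alcohol is tolerated, the E-enone forms directly, and only a mild acetate cleavage follows.
- Weak points: the difficulty is moved to A5. Its stereocentre needs a separate asymmetric step, and iodination of the 4-methoxy-dihydrobenzofuran must choose C7 over C5. The three-component coupling competes with direct Heck arylation of A6, and CO insertion into an electron-rich ortho-alkoxy aryl palladium species is slow. Pressurised CO is needed.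
- Comparison: this road is clearly better in late-stage convergence and in steps after A5. The chosen plan avoids any regioselective functionalisation of ring A and any carbonylation selectivity question.

**Alternative 3:** The cuts are O1–C7a and C7–C(=O). The lithium alkoxide of (R)-1-(2-fluoro-6-methoxyphenyl)-3-(methoxymethoxy)-3-methylbutan-2-ol A8 (n-BuLi) would be lithiated ortho to fluorine (LiN(i-Pr)2 or s-BuLi). Loss of LiF gives the C7≡C7a aryne, the alkoxide adds at C7a to close the dihydrofuran, and the C7 aryllithium is acylated by (E)-N-methoxy-3-[4-(methoxymethoxy)phenyl]-N-methylprop-2-enamide A9 to give the bis(methoxymethyl) ether of the target A7.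
- Merits: it is probably the shortest route. Ring closure and acylation occur in one flask from a simple fluoroarene, and the aryne mechanism fixes the acyl group at C7.
- Weak points: three organolithium events must follow each other cleanly. Lithiation ortho to OMe (C5) competes. The aryllithium can be protonated by the amine or add in conjugate fashion to A9. The final acid removal of a tertiary methoxymethyl ether takes place next to an enone. A8 still needs the same kind of chiral epoxide as the chosen route.
- Comparison: this road wins on step count. The chosen plan forms ring A and attaches the chalcone under neutral thermal conditions with no strong base near the enone, and ends with a fluoride deprotection.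

Key step: step 14

## Route

Step 1
Reactants: 1 methyl (R)-2,2-dimethyl-1,3-dioxolane-4-carboxylate
Product: 2 (R)-2-(2,2-dimethyl-1,3-dioxolan-4-yl)propan-2-ol
Conditions: MeMgBr (3 equiv), THF, 0 °C → rt; aq. NH4Cl
Reagents that add atoms: methylmagnesium bromide, C[Mg]Br
Why: Double Grignard addition to an ester; addition is faster than enolisation of the α-alkoxy ester, and the stereocentre is not a reacting centre, so its configuration should be kept.

Step 2
Reactants: 2 (R)-2-(2,2-dimethyl-1,3-dioxolan-4-yl)propan-2-ol
Product: 3 (R)-tert-butyl{[2-(2,2-dimethyl-1,3-dioxolan-4-yl)propan-2-yl]oxy}dimethylsilane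
Conditions: TBSOTf, 2,6-lutidine, CH2Cl2, 0 °C → rt
Reagents that add atoms: tert-butyldimethylsilyl trifluoromethanesulfonate, CC(C)(C)[Si](C)(C)OS(=O)(=O)C(F)(F)F
Why: Silyl triflate silylation of a hindered tertiary alcohol; the buffered, cold conditions should leave the acetonide intact.

Step 3
Reactants: 3 (R)-tert-butyl{[2-(2,2-dimethyl-1,3-dioxolan-4-yl)propan-2-yl]oxy}dimethylsilane
Product: 4 (R)-3-(tert-butyldimethylsilyloxy)-3-methylbutane-1,2-diol
Conditions: AcOH–H2O–THF (3:1:1), 40 °C
Reagents that add atoms: none
Why: Acid hydrolysis of a terminal isopropylidene acetal; a tertiary tert-butyldimethylsilyl ether is hindered enough to survive aqueous acetic acid.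

Step 4
Reactants: 4 (R)-3-(tert-butyldimethylsilyloxy)-3-methylbutane-1,2-diol
Product: 6 (R)-tert-butyldimethyl{[2-(oxiran-2-yl)propan-2-yl]oxy}silane, via primary tosylate 5 (not isolated)
Conditions: TsCl, Et3N, Bu2SnO (cat.), CH2Cl2, 0 °C → rt; then K2CO3, MeOH, 0 °C → rt
Reagents that add atoms: none
Why: Stannylene-catalysed sulfonylation picks the primary hydroxyl of the 1,2-diol, and intramolecular Williamson closure by the secondary alkoxide then gives the epoxide. The C–O bond at the stereocentre is not broken (retention), and the 3-exo closure should be faster than silyl migration to the alkoxide.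

Step 5
Reactants: 6 (R)-tert-butyldimethyl{[2-(oxiran-2-yl)propan-2-yl]oxy}silane; 7 trimethylsilylacetylene
Product: 8 (R)-2-(tert-butyldimethylsilyloxy)-2-methyl-6-(trimethylsilyl)hex-5-yn-3-ol
Conditions: 7, n-BuLi, THF, −78 °C; BF3·OEt2, then 6, −78 °C; aq. NH4Cl
Reagents that add atoms: none
Why: BF3-promoted opening of a terminal epoxide by a lithium acetylide at the unhindered CH2. The stereocentre is untouched, and the alkoxide is held as a borate, which suppresses silyl migration.

Step 6
Reactants: 8 (R)-2-(tert-butyldimethylsilyloxy)-2-methyl-6-(trimethylsilyl)hex-5-yn-3-ol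
Product: 9 (R)-2-(tert-butyldimethylsilyloxy)-2-methylhex-5-yn-3-ol
Conditions: K2CO3 (cat.), MeOH, 0 °C → rt
Reagents that add atoms: none
Why: Methanolysis of the C(sp)–Si bond; the tertiary silyl ether is inert to catalytic carbonate in methanol at this temperature.

Step 7
Reactants: 9 (R)-2-(tert-butyldimethylsilyloxy)-2-methylhex-5-yn-3-ol
Product: 10 (R)-2-[2-(tert-butyldimethylsilyloxy)propan-2-yl]-2,3-dihydrofuran
Conditions: W(CO)6 (cat.), DABCO, THF, hν (350 nm), 60 °C
Reagents that add atoms: none
Why: Endo-selective cycloisomerisation of a but-3-yn-1-ol through a tungsten vinylidene: the hydroxyl adds to the metal-bound terminal carbon and protodemetalation releases the cyclic enol ether. The protected tertiary oxygen cannot compete, and the stereocentre is a spectator.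

Step 8
Reactants: 10 (R)-2-[2-(tert-butyldimethylsilyloxy)propan-2-yl]-2,3-dihydrofuran; 11 trichloroacetyl chloride
Product: 12 2,2,2-trichloro-1-{(R)-5-[2-(tert-butyldimethylsilyloxy)propan-2-yl]-4,5-dihydrofuran-3-yl}ethan-1-one
Conditions: pyridine, CH2Cl2, 0 °C → rt
Reagents that add atoms: none
Why: Electrophilic β-acylation of an enol ether by the very reactive trichloroacetyl chloride; loss of the proton with pyridine restores the enol ether as a vinylogous ester.

Step 9
Reactants: 12 2,2,2-trichloro-1-{(R)-5-[2-(tert-butyldimethylsilyloxy)propan-2-yl]-4,5-dihydrofuran-3-yl}ethan-1-one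
Product: 13 methyl (R)-5-[2-(tert-butyldimethylsilyloxy)propan-2-yl]-4,5-dihydrofuran-3-carboxylate
Conditions: MeOH, K2CO3 (cat.), 0 °C → rt
Reagents that add atoms: methanol, CO
Why: Haloform-type cleavage: methoxide adds to the trichloromethyl ketone and trichloromethanide leaves, giving the methyl ester and chloroform.

Step 10
Reactants: 13 methyl (R)-5-[2-(tert-butyldimethylsilyloxy)propan-2-yl]-4,5-dihydrofuran-3-carboxylate
Product: 14 (R)-4-(1-methoxyethenyl)-2-[2-(tert-butyldimethylsilyloxy)propan-2-yl]-2,3-dihydrofuran
Conditions: Cp2TiMe2 (3 equiv), toluene–THF, 65 °C, dark; filtration through basic Al2O3 with Et3N in the eluent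
Reagents that add atoms: dimethyltitanocene, [CH3-].[CH3-].[Ti+4].c1cc[cH-]c1.c1cc[cH-]c1
Why: Petasis methylenation: Cp2Ti=CH2 formed on heating adds to the ester carbonyl and the oxatitanacyclobutane collapses to the methyl enol ether. The reagent is non-acidic, which suits the acid-labile 2-methoxy diene.

Step 11
Reactants: 15 4-hydroxybenzaldehyde
Product: 16 4-(tert-butyldimethylsilyloxy)benzaldehyde
Conditions: TBSCl, imidazole, DMF, rt
Reagents that add atoms: tert-butyldimethylsilyl chloride, CC(C)(C)[Si](C)(C)Cl
Why: Standard imidazole-mediated silylation of a phenol.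

Step 12
Reactants: 16 4-(tert-butyldimethylsilyloxy)benzaldehyde; 17 diethyl {2-[methoxy(methyl)amino]-2-oxoethyl}phosphonate
Product: 18 (E)-3-[4-(tert-butyldimethylsilyloxy)phenyl]-N-methoxy-N-methylprop-2-enamide
Conditions: NaH, THF, 0 °C → rt
Reagents that add atoms: none
Why: Horner–Wadsworth–Emmons olefination with a stabilised phosphonate carbanion, which gives the E-alkene under thermodynamic control of the oxaphosphetane.

Step 13
Reactants: 18 (E)-3-[4-(tert-butyldimethylsilyloxy)phenyl]-N-methoxy-N-methylprop-2-enamide; 19 ethynylmagnesium bromide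
Product: 20 (E)-1-[4-(tert-butyldimethylsilyloxy)phenyl]pent-1-en-4-yn-3-one
Conditions: THF, −20 → 0 °C; inverse quench into cold aq. NaHSO4
Reagents that add atoms: none
Why: Weinreb ketone synthesis: the chelated tetrahedral adduct prevents over-addition and collapses only on work-up. The acidic inverse quench protonates the released amine before it can add to the ynone, and the E-alkene is not involved.

Step 14
Reactants: 14 (R)-4-(1-methoxyethenyl)-2-[2-(tert-butyldimethylsilyloxy)propan-2-yl]-2,3-dihydrofuran; 20 (E)-1-[4-(tert-butyldimethylsilyloxy)phenyl]pent-1-en-4-yn-3-one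
Product: 22 (E)-1-{(R)-2-[2-(tert-butyldimethylsilyloxy)propan-2-yl]-4-methoxy-2,3-dihydro-1-benzofuran-7-yl}-3-[4-(tert-butyldimethylsilyloxy)phenyl]prop-2-en-1-one, via tetrahydrobenzofuran cycloadduct 21 (not isolated)
Conditions: 14 (1.1 equiv), 20, toluene, 70 °C; then 0 °C, DDQ (1.1 equiv), 0 °C → rt
Reagents that add atoms: none
Why: Thermal normal-electron-demand Diels–Alder reaction followed by dehydrogenation in the same flask; the closest known reaction type is the cycloaddition of 1,3-dioxygenated dienes with terminal ynones and aromatization of the adduct to a resorcinol ether. The diene carbon C5, which lies β to the methoxy group and carries the largest HOMO coefficient, bonds to the unsubstituted alkyne carbon C6, and the oxygen-bearing C7a bonds to the acyl-bearing C7, so both donors reinforce one orientation and the acyl group lands next to O1 and para to OMe. Ring A is closed in a single intermolecular [4+2] event in which C5–C6 and C7–C7a form together from the s-cis diene, a conformation that its 2,3-disubstitution favours. The terminal ynone is far more dienophilic than the β-aryl enone on the other side of the carbonyl, which is β-substituted and deactivated by the p-silyloxyphenyl donor, so only the alkyne should react. Cycloadduct 21 is a 1,4-cyclohexadiene with H on C7a and H2 on C5; DDQ should abstract hydride from C7a because the resulting cation is stabilised by O1 and, through C3a=C4, by the methoxy group, and loss of a proton from C5 then gives the arene with both oxygens retained. This oxidation has to outrun loss of O1 from C7a (vinylogous β-elimination through the C5 dienolate, or acid ionisation), which is why the medium is kept neutral and DDQ is added cold as soon as 20 is consumed. No lasting stereocentre is formed: the C7a centre of 21 is erased on aromatization, and C2, set in compound 1, is a spectator. Only a slight excess of DDQ at or below room temperature is used so that the C2–C3 bond of the dihydrofuran is not dehydrogenated.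

Step 15
Reactants: 22 (E)-1-{(R)-2-[2-(tert-butyldimethylsilyloxy)propan-2-yl]-4-methoxy-2,3-dihydro-1-benzofuran-7-yl}-3-[4-(tert-butyldimethylsilyloxy)phenyl]prop-2-en-1-one
Product: 23 (E)-1-[(R)-2-(2-hydroxypropan-2-yl)-4-methoxy-2,3-dihydro-1-benzofuran-7-yl]-3-(4-hydroxyphenyl)prop-2-en-1-one
Conditions: TBAF (excess), THF, rt → 50 °C; aq. NH4Cl
Reagents that add atoms: none
Why: Fluoride cleaves the aryl silyl ether at once and the hindered tertiary silyl ether on warming; the enone, the aryl methyl ether and the stereocentre are inert to these conditions.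

## Compound list

1 | methyl (R)-2,2-dimethyl-1,3-dioxolane-4-carboxylate | COC(=O)[C@H]1COC(C)(C)O1 | starting material
2 | (R)-2-(2,2-dimethyl-1,3-dioxolan-4-yl)propan-2-ol | CC(C)(O)[C@H]1COC(C)(C)O1 | intermediate
3 | (R)-tert-butyl{[2-(2,2-dimethyl-1,3-dioxolan-4-yl)propan-2-yl]oxy}dimethylsilane | CC(C)(O[Si](C)(C)C(C)(C)C)[C@H]1COC(C)(C)O1 | intermediate
4 | (R)-3-(tert-butyldimethylsilyloxy)-3-methylbutane-1,2-diol | CC(C)(O[Si](C)(C)C(C)(C)C)[C@H](O)CO | intermediate
5 | (R)-3-(tert-butyldimethylsilyloxy)-2-hydroxy-3-methylbutyl 4-methylbenzenesulfonate | CC(C)(O[Si](C)(C)C(C)(C)C)[C@H](O)COS(=O)(=O)c1ccc(C)cc1 | intermediate (not isolated)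
6 | (R)-tert-butyldimethyl{[2-(oxiran-2-yl)propan-2-yl]oxy}silane | CC(C)(O[Si](C)(C)C(C)(C)C)[C@H]1CO1 | intermediate
7 | trimethylsilylacetylene | C#C[Si](C)(C)C | starting material
8 | (R)-2-(tert-butyldimethylsilyloxy)-2-methyl-6-(trimethylsilyl)hex-5-yn-3-ol | CC(C)(O[Si](C)(C)C(C)(C)C)[C@H](O)CC#C[Si](C)(C)C | intermediate
9 | (R)-2-(tert-butyldimethylsilyloxy)-2-methylhex-5-yn-3-ol | CC(C)(O[Si](C)(C)C(C)(C)C)[C@H](O)CC#C | intermediate
10 | (R)-2-[2-(tert-butyldimethylsilyloxy)propan-2-yl]-2,3-dihydrofuran | CC(C)(O[Si](C)(C)C(C)(C)C)[C@H]1CC=CO1 | intermediate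
11 | trichloroacetyl chloride | O=C(Cl)C(Cl)(Cl)Cl | starting material
12 | 2,2,2-trichloro-1-{(R)-5-[2-(tert-butyldimethylsilyloxy)propan-2-yl]-4,5-dihydrofuran-3-yl}ethan-1-one | CC(C)(O[Si](C)(C)C(C)(C)C)[C@H]1CC(C(=O)C(Cl)(Cl)Cl)=CO1 | intermediate
13 | methyl (R)-5-[2-(tert-butyldimethylsilyloxy)propan-2-yl]-4,5-dihydrofuran-3-carboxylate | COC(=O)C1=CO[C@@H](C(C)(C)O[Si](C)(C)C(C)(C)C)C1 | intermediate
14 | (R)-4-(1-methoxyethenyl)-2-[2-(tert-butyldimethylsilyloxy)propan-2-yl]-2,3-dihydrofuran | COC(=C)C1=CO[C@@H](C(C)(C)O[Si](C)(C)C(C)(C)C)C1 | intermediate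
15 | 4-hydroxybenzaldehyde | O=Cc1ccc(O)cc1 | starting material
16 | 4-(tert-butyldimethylsilyloxy)benzaldehyde | O=Cc1ccc(O[Si](C)(C)C(C)(C)C)cc1 | intermediate
17 | diethyl {2-[methoxy(methyl)amino]-2-oxoethyl}phosphonate | CCOP(=O)(CC(=O)N(C)OC)OCC | starting material
18 | (E)-3-[4-(tert-butyldimethylsilyloxy)phenyl]-N-methoxy-N-methylprop-2-enamide | CON(C)C(=O)/C=C/c1ccc(O[Si](C)(C)C(C)(C)C)cc1 | intermediate
19 | ethynylmagnesium bromide | C#C[Mg]Br | starting material
20 | (E)-1-[4-(tert-butyldimethylsilyloxy)phenyl]pent-1-en-4-yn-3-one | C#CC(=O)/C=C/c1ccc(O[Si](C)(C)C(C)(C)C)cc1 | intermediate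
21 | (E)-1-{(2R)-2-[2-(tert-butyldimethylsilyloxy)propan-2-yl]-4-methoxy-2,3,5,7a-tetrahydro-1-benzofuran-7-yl}-3-[4-(tert-butyldimethylsilyloxy)phenyl]prop-2-en-1-one (both C7a epimers) | COC1=C2C[C@H](C(C)(C)O[Si](C)(C)C(C)(C)C)OC2C(C(=O)/C=C/c2ccc(O[Si](C)(C)C(C)(C)C)cc2)=CC1 | intermediate (not isolated)
22 | (E)-1-{(R)-2-[2-(tert-butyldimethylsilyloxy)propan-2-yl]-4-methoxy-2,3-dihydro-1-benzofuran-7-yl}-3-[4-(tert-butyldimethylsilyloxy)phenyl]prop-2-en-1-one | COc1ccc(C(=O)/C=C/c2ccc(O[Si](C)(C)C(C)(C)C)cc2)c2c1C[C@H](C(C)(C)O[Si](C)(C)C(C)(C)C)O2 | intermediate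
23 | (E)-1-[(R)-2-(2-hydroxypropan-2-yl)-4-methoxy-2,3-dihydro-1-benzofuran-7-yl]-3-(4-hydroxyphenyl)prop-2-en-1-one | COc1ccc(C(=O)/C=C/c2ccc(O)cc2)c2c1C[C@H](C(C)(C)O)O2 | target

## Step count and risks

Total: 15 steps. Longest linear sequence: 12 steps (steps 1–10, 14 and 15, from compound 1). The enynone arm (steps 11–13) is three steps.

**Step 14 (key step).** The cross-conjugated enynone 20 may polymerise or react at its enone while the cycloaddition is being driven to completion at 70 °C. The longer cycloadduct 21 then waits for the oxidant, the more it can aromatise by loss of O1 from C7a instead of by dehydrogenation, which gives a ring-opened arene that cannot be returned to the route. Over-oxidation of the C2–C3 bond by excess DDQ is a lesser concern.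
Fallback: separate ring formation from chalcone assembly by using a smaller and more reactive dienophile. Setting out from 14, cycloaddition with but-3-yn-2-one at or below room temperature should give the unisolated adduct 1-{(2R)-2-[2-(tert-butyldimethylsilyloxy)propan-2-yl]-4-methoxy-2,3,5,7a-tetrahydro-1-benzofuran-7-yl}ethan-1-one F1. Immediate cold DDQ oxidation should give the methyl ketone 1-{(R)-2-[2-(tert-butyldimethylsilyloxy)propan-2-yl]-4-methoxy-2,3-dihydro-1-benzofuran-7-yl}ethan-1-one F2. Claisen–Schmidt condensation of F2 with aldehyde 15 (KOH, EtOH) should give (E)-1-{(R)-2-[2-(tert-butyldimethylsilyloxy)propan-2-yl]-4-methoxy-2,3-dihydro-1-benzofuran-7-yl}-3-(4-hydroxyphenyl)prop-2-en-1-one F3, and the fluoride treatment of step 15 brings the sequence back to the route at 23.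

**Step 10.** Methylenation of a vinylogous carbonate is slower than that of a simple ester, and the 2-methoxy diene 14 may be hydrolysed to the methyl ketone or polymerised by titanium residues or traces of acid during isolation.
Fallback: build the diene by cross-coupling instead of carbonyl methylenation. Setting out from 10, iodination of the enol ether β-carbon (N-iodosuccinimide, AgNO3 cat.) should give (R)-4-iodo-2-[2-(tert-butyldimethylsilyloxy)propan-2-yl]-2,3-dihydrofuran F4. Negishi coupling (Pd(PPh3)4, THF) with chloro(1-methoxyethenyl)zinc F5, made in the flask from methyl vinyl ether, t-BuLi and ZnCl2, returns to the route at 14.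

**Step 7.** The secondary hydroxyl lies next to a quaternary silyloxy carbon and may trap the tungsten vinylidene slowly. Catalyst decay, alkyne oligomerisation or acid-induced loss of the product enol ether could then dominate.
Fallback: reach the dihydrofuran through a lactol. Setting out from 6, CuI-catalysed opening with allylmagnesium bromide should give (R)-2-(tert-butyldimethylsilyloxy)-2-methylhept-6-en-3-ol F6. Ozonolysis with PPh3 work-up should give the lactol (5R)-5-[2-(tert-butyldimethylsilyloxy)propan-2-yl]oxolan-2-ol F7. Treatment with MsCl and Et3N should form (5R)-5-[2-(tert-butyldimethylsilyloxy)propan-2-yl]oxolan-2-yl methanesulfonate F8 (not isolated), which eliminates to return to the route at 10.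

**Step 13.** On quenching, the released N,O-dimethylhydroxylamine may add in conjugate fashion to the new terminal ynone, and the ynone may oligomerise on concentration.
Fallback: reach the ketone by oxidation, with no amine present when it forms. Setting out from 18, reduction with i-Bu2AlH should give (E)-3-[4-(tert-butyldimethylsilyloxy)phenyl]prop-2-enal F9. Addition of 19 should give (E)-1-[4-(tert-butyldimethylsilyloxy)phenyl]pent-1-en-4-yn-3-ol F10 (racemic), and MnO2 oxidation returns to the route at 20.

## Further compounds

F1 | step 14 | 1-{(2R)-2-[2-(tert-butyldimethylsilyloxy)propan-2-yl]-4-methoxy-2,3,5,7a-tetrahydro-1-benzofuran-7-yl}ethan-1-one | COC1=C2C[C@H](C(C)(C)O[Si](C)(C)C(C)(C)C)OC2C(C(C)=O)=CC1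
F2 | step 14 | 1-{(R)-2-[2-(tert-butyldimethylsilyloxy)propan-2-yl]-4-methoxy-2,3-dihydro-1-benzofuran-7-yl}ethan-1-one | COc1ccc(C(C)=O)c2c1C[C@H](C(C)(C)O[Si](C)(C)C(C)(C)C)O2
F3 | step 14 | (E)-1-{(R)-2-[2-(tert-butyldimethylsilyloxy)propan-2-yl]-4-methoxy-2,3-dihydro-1-benzofuran-7-yl}-3-(4-hydroxyphenyl)prop-2-en-1-one | COc1ccc(C(=O)/C=C/c2ccc(O)cc2)c2c1C[C@H](C(C)(C)O[Si](C)(C)C(C)(C)C)O2
F4 | step 10 | (R)-4-iodo-2-[2-(tert-butyldimethylsilyloxy)propan-2-yl]-2,3-dihydrofuran | CC(C)(O[Si](C)(C)C(C)(C)C)[C@H]1CC(I)=CO1
F5 | step 10 | chloro(1-methoxyethenyl)zinc | COC(=C)[Zn]Cl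
F6 | step 7 | (R)-2-(tert-butyldimethylsilyloxy)-2-methylhept-6-en-3-ol | CC(C)(O[Si](C)(C)C(C)(C)C)[C@H](O)CCC=C
F7 | step 7 | (5R)-5-[2-(tert-butyldimethylsilyloxy)propan-2-yl]oxolan-2-ol | CC(C)(O[Si](C)(C)C(C)(C)C)[C@H]1CCC(O)O1
F8 | step 7 | (5R)-5-[2-(tert-butyldimethylsilyloxy)propan-2-yl]oxolan-2-yl methanesulfonate | CC(C)(O[Si](C)(C)C(C)(C)C)[C@H]1CCC(OS(C)(=O)=O)O1
F9 | step 13 | (E)-3-[4-(tert-butyldimethylsilyloxy)phenyl]prop-2-enal | O=C/C=C/c1ccc(O[Si](C)(C)C(C)(C)C)cc1
F10 | step 13 | (E)-1-[4-(tert-butyldimethylsilyloxy)phenyl]pent-1-en-4-yn-3-ol | C#CC(O)/C=C/c1ccc(O[Si](C)(C)C(C)(C)C)cc1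
A1 | alternative 1 | tert-butyl (R)-7-bromo-4-methoxy-2,3-dihydro-1-benzofuran-2-carboxylate | COc1ccc(Br)c2c1C[C@H](C(=O)OC(C)(C)C)O2
A2 | alternative 1 | 6-bromo-3-methoxy-2-[(4-methylphenyl)sulfonylmethyl]phenol | COc1ccc(Br)c(O)c1CS(=O)(=O)c1ccc(C)cc1
A3 | alternative 1 | tert-butyl bromoacetate | CC(C)(C)OC(=O)CBr
A4 | alternative 2 | 4-{(E)-3-[(R)-2-(2-hydroxypropan-2-yl)-4-methoxy-2,3-dihydro-1-benzofuran-7-yl]-3-oxoprop-1-enyl}phenyl acetate | COc1ccc(C(=O)/C=C/c2ccc(OC(C)=O)cc2)c2c1C[C@H](C(C)(C)O)O2
A5 | alternative 2 | (R)-2-(7-iodo-4-methoxy-2,3-dihydro-1-benzofuran-2-yl)propan-2-ol | COc1ccc(I)c2c1C[C@H](C(C)(C)O)O2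
A6 | alternative 2 | 4-acetoxystyrene | C=Cc1ccc(OC(C)=O)cc1
A7 | alternative 3 | (E)-1-{(R)-4-methoxy-2-[2-(methoxymethoxy)propan-2-yl]-2,3-dihydro-1-benzofuran-7-yl}-3-[4-(methoxymethoxy)phenyl]prop-2-en-1-one | COc1ccc(C(=O)/C=C/c2ccc(OCOC)cc2)c2c1C[C@H](C(C)(C)OCOC)O2
A8 | alternative 3 | (R)-1-(2-fluoro-6-methoxyphenyl)-3-(methoxymethoxy)-3-methylbutan-2-ol | COc1cccc(F)c1C[C@H](C(C)(C)OCOC)O
A9 | alternative 3 | (E)-N-methoxy-3-[4-(methoxymethoxy)phenyl]-N-methylprop-2-enamide | CON(C)C(=O)/C=C/c1ccc(OCOC)cc1
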